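## Target check
The SMILES is a flavanone with a 7-OH on the A ring. The B ring carries a 3'-prenyl group and a 2,2-dimethylchromene fused across C4'–C5'. CIP analysis of the [C@H] centre gives **(2R)**, the enantiomer of natural (2S)-flavanones.

**Assumptions (one line each):**
- The route is written for the catalyst pseudoenantiomer that delivers the (R) sense. The catalyst series is to be confirmed by chiral HPLC against a racemic sample.
- The free 7-OH is tolerated in the Claisen–Schmidt and cyclisation steps.

## Retrosynthesis
1. The flavanone C2 stereocentre comes from an enantioselective intramolecular oxa-Michael closure (pyranone ring) of 2'-hydroxychalcone **8**.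
2. Chalcone **8** comes from a Claisen–Schmidt condensation of resacetophenone (**7**) with the chromene-aldehyde **6**.
3. The dimethylchromene ring of **6** is built by aryl propargyl ether formation, then thermal Claisen/6π-electrocyclisation, on 3-prenyl-4-hydroxybenzaldehyde (**3**).
4. **3** comes from ortho C-prenylation of 4-hydroxybenzaldehyde (**1**).
5. Ring order: the chromene ring forms first, then the A-ring C–C bond (chalcone), and the pyranone ring last, which sets C2.

## Route

**Step 1**
Reactants: **1** 4-hydroxybenzaldehyde; **2** prenyl bromide (1-bromo-3-methylbut-2-ene)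
Product: **3** 4-hydroxy-3-(3-methylbut-2-enyl)benzaldehyde
Conditions: NaOH (1.0 equiv), H2O, 0 °C to rt, 24 h; then dilute HCl
Reagents that add atoms: prenyl bromide, CC(C)=CCBr
Why: Phenoxide C-alkylation in water (hydrogen-bonded oxygen) favours SN2 attack at the free ortho carbon by the prenyl bromide. Prenyl stays linear, and the O-prenyl and di-prenyl by-products are removed by chromatography. No stereocentre is formed.

**Step 2**
Reactants: **3**; **4** 3-chloro-3-methylbut-1-yne
Product: **5** 3-prenyl-4-[(2-methylbut-3-yn-2-yl)oxy]benzaldehyde
Conditions: K2CO3, KI, cat. CuI, DMF, 60 °C, 12 h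
Reagents that add atoms: 3-chloro-3-methylbut-1-yne, CC(C)(Cl)C#C
Why: Williamson-type O-propargylation of the phenoxide, with Cu/I⁻ assisting displacement at the tertiary propargylic chloride. The aldehyde and prenyl alkene are untouched.

**Step 3**
Reactant: **5**
Product: **6** 2,2-dimethyl-8-(3-methylbut-2-enyl)-2H-chromene-6-carbaldehyde
Conditions: PhNEt2, 210 °C (reflux), N2, 4 h
Reagents that add atoms: none (thermal isomerisation)
Why: Aryl propargyl ether Claisen rearrangement goes to the only free ortho carbon (C5). Enolisation then gives the allenyl/ortho-quinone methide, and a 1,5-H shift and 6π-oxa-electrocyclisation close the 2,2-dimethyl-2H-chromene. The prenyl group is placed adjacent to the ring oxygen, as in the target.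

**Step 4**
Reactants: **6**; **7** 2',4'-dihydroxyacetophenone
Product: **8** (E)-1-(2,4-dihydroxyphenyl)-3-(2,2-dimethyl-8-prenyl-2H-chromen-6-yl)prop-2-en-1-one
Conditions: 50% aq KOH, EtOH, rt, 48–72 h, N2; then cold 1 M HCl to pH ~5
Reagents that add atoms: 2',4'-dihydroxyacetophenone, CC(=O)c1ccc(O)cc1O
Why: Claisen–Schmidt aldol condensation. The phenolate dianion of **7** deactivates spontaneous cyclisation, so the open (E)-chalcone accumulates. Mild acidification avoids chromene opening and racemic flavanone formation.

**Step 5**
Reactant: **8**
Product: **9** (2R)-7-hydroxy-flavanone bearing the 3'-prenyl-4',5'-dimethylchromene B ring, i.e. ent-abyssinone III (target)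
Conditions: quinidine- or quinine-derived bifunctional squaramide (10 mol %; pseudoenantiomer chosen for the configuration of **9**), toluene (0.05 M), 25 °C, 72 h
Reagents that add atoms: none (isomerisation)
Why: Enantioselective intramolecular oxa-Michael (6-endo-trig) cyclisation. The catalyst's tertiary amine orients the 2'-phenol and its squaramide NHs bind the enone carbonyl, so the phenol attacks one enone face and sets C2 as (R). The C2 centre can racemise by retro-oxa-Michael under basic conditions, so the reaction is run mildly and stopped at high conversion.

## Compound list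
1 | 4-hydroxybenzaldehyde | O=Cc1ccc(O)cc1 | starting material
2 | prenyl bromide | CC(C)=CCBr | starting material
3 | 4-hydroxy-3-prenylbenzaldehyde | O=Cc1ccc(O)c(CC=C(C)C)c1 | intermediate
4 | 3-chloro-3-methylbut-1-yne | CC(C)(Cl)C#C | starting material
5 | 3-prenyl-4-[(2-methylbut-3-yn-2-yl)oxy]benzaldehyde | O=Cc1ccc(OC(C)(C)C#C)c(CC=C(C)C)c1 | intermediate
6 | 2,2-dimethyl-8-prenyl-2H-chromene-6-carbaldehyde | O=Cc1cc(CC=C(C)C)c2OC(C)(C)C=Cc2c1 | intermediate
7 | 2',4'-dihydroxyacetophenone | CC(=O)c1ccc(O)cc1O | starting material
8 | (E)-2'-hydroxychalcone (4'-OH, chromene/prenyl B ring) | O=C(/C=C/c1cc(CC=C(C)C)c2OC(C)(C)C=Cc2c1)c1ccc(O)cc1O | intermediate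
9 | ent-abyssinone III, (2R) | CC(C)=CCc1cc([C@H]2CC(=O)c3ccc(O)cc3O2)cc2c1OC(C)(C)C=C2 | target

## Totals
Total steps: 5. Longest linear sequence: 5 (1 → 3 → 5 → 6 → 8 → 9).

## Three steps most likely to fail
1. **Step 5 (enantioselectivity):** free-phenol chalcones often give only moderate ee, and the product can racemise by retro-oxa-Michael.
   - Fallback: cyclise **8** non-selectively (NaOAc, EtOH, reflux) to racemic **9** and resolve it by preparative chiral-phase HPLC. Alternatively, use a different disconnection, a Pd- or Rh-catalysed asymmetric conjugate arylation of 7-hydroxychromone with the corresponding B-ring arylboronic acid.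
2. **Step 1 (regioselectivity and yield):** direct C-prenylation can give mixtures of O-, C-, and di-prenylated products in modest yield.
   - Fallback: start from 2-prenylphenol. Build the chromene by propargylation and thermal cyclisation, then install the CHO group last by Rieche formylation (Cl2CHOMe, TiCl4) para to the ring oxygen.
3. **Step 3 (thermal chromene formation):** at ~210 °C the aldehyde and prenyl group may decompose, and the chromene may polymerise.
   - Fallback: skip the propargyl ether. Condense **3** directly with 3-methylbut-2-enal, PhB(OH)2 and AcOH in refluxing toluene (boronate-directed ortho-alkenylation/6π-electrocyclisation).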